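**Plan**

1. Cuts: both acetates go back to a 2-keto 15-methyl ester (the C2 carbinol is made last, by reduction). Ring B is opened at C10–C9 (H-5 removed, H-7 restored) to a monocyclic tetraene ester. The C5–C6 bond is then cut to an enol triflate and an alkylborane.
2. Forward: ring A (C1–C5, C10 and its three methyls) is ketoisophorone; the chain C6–C17 is methyl geranate plus one carbon. The two are joined at C5–C6, and ring B (C5–C6–C7–C8–C9–C10) is closed last.
3. Enabling feature: ring B is a cyclohexene in which the quaternary, methyl-bearing C10 is bonded to C9, the allylic carbon of the methyl-substituted C7=C8 bond. This C10(CH3)–C9–C8(CH3)=C7 array is the footprint of a tertiary C10 cation adding to an (E)-C8=C9 alkene with loss of H-7. C13=C14 is carried as an enoate so the cascade stops at the bicycle.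
4. Stereochemistry: one stereocenter is set by catalysis (the C2 carbinol, asymmetric transfer hydrogenation). It relays C5, C10 and C9 in the ring closure. C2 is then inverted by oxidation and reduction under control of the axial C4 and C10 methyls, which gives the axial acetate.

Key step: step 8

Remark: labdane numbering (C1–C20) is used for all ring positions, and methyl (2E)-geranate is taken to be commercially available as the single E isomer.

**Route**

Step 1
Reactants: 1 methyl (2E)-geranate
Product: 2 methyl (2E,6E)-8-hydroxy-3,7-dimethylocta-2,6-dienoate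
Conditions: SeO2 (cat.), t-BuOOH, salicylic acid (cat.), CH2Cl2, rt
Reagents that add atoms: tert-butyl hydroperoxide, CC(C)(C)OO (terminal oxidant); selenium dioxide, O=[Se]=O (catalytic oxygen carrier)
Why: Catalytic SeO2 allylic oxidation (ene reaction then [2,3]-shift) should attack only the electron-rich 6,7-alkene at its (E)-methyl group, so the 6E geometry is kept and the conjugated 2,3-alkene is untouched.

Step 2
Reactants: 2 methyl (2E,6E)-8-hydroxy-3,7-dimethylocta-2,6-dienoate
Product: 3 methyl (2E,6E)-3,7-dimethyl-8-oxoocta-2,6-dienoate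
Conditions: MnO2, CH2Cl2, rt
Reagents that add atoms: none
Why: MnO2 oxidation is selective for the allylic alcohol and should give the enal without touching the ester or either alkene geometry.

Step 3
Reactants: 3 methyl (2E,6E)-3,7-dimethyl-8-oxoocta-2,6-dienoate
Product: 4 methyl (2E,6E)-3,7-dimethylnona-2,6,8-trienoate
Conditions: Ph3PCH3Br, KOt-Bu, THF, 0 °C to rt
Reagents that add atoms: methyltriphenylphosphonium bromide, C[P+](c1ccccc1)(c1ccccc1)c1ccccc1.[Br-]
Why: Wittig methylenation with the non-stabilised ylide reacts at the aldehyde only and supplies C6 as a terminal vinyl group without a new stereo element.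

Step 4
Reactants: 5 ketoisophorone
Product: 6 (R)-phorenol, (4R)-4-hydroxy-2,6,6-trimethylcyclohex-2-en-1-one
Conditions: RuCl(p-cymene)[(R,R)-TsDPEN] (cat.), i-PrOH, rt
Reagents that add atoms: none
Why: Noyori-type asymmetric transfer hydrogenation should reduce only the less hindered, alkene-flanked carbonyl, and with the C=C as the π-directing group the (R,R)-catalyst is expected to give the (4R) carbinol, the one stereocenter from which all others are derived.

Step 5
Reactants: 6 (R)-phorenol
Product: 7 (1R)-3,5,5-trimethyl-4-oxocyclohex-2-en-1-yl acetate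
Conditions: Ac2O, pyridine, DMAP (cat.), CH2Cl2, 0 °C to rt
Reagents that add atoms: acetic anhydride, CC(=O)OC(C)=O
Why: DMAP-catalysed acetylation gives an ester that should survive the hydride, palladium and acid steps and can be removed selectively before the C2 inversion.

Step 6
Reactants: 7 (1R)-3,5,5-trimethyl-4-oxocyclohex-2-en-1-yl acetate
Product: 9 (4S)-4-acetoxy-2,6,6-trimethylcyclohex-1-en-1-yl trifluoromethanesulfonate, via lithium enolate 8 (not isolated)
Conditions: L-Selectride, THF, −78 °C; then PhNTf2, −78 to 0 °C
Reagents that add atoms: N-phenyl-bis(trifluoromethanesulfonimide), O=S(=O)(N(c1ccccc1)S(=O)(=O)C(F)(F)F)C(F)(F)F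
Why: Reductive triflation: the carbonyl is shielded by the gem-dimethyl group and the α-methyl, so hydride should add 1,4 and give regiospecifically the tetrasubstituted enolate 8, which is O-sulfonylated without touching the carbinol center.

Step 7
Reactants: 4 methyl (2E,6E)-3,7-dimethylnona-2,6,8-trienoate; 9 (4S)-4-acetoxy-2,6,6-trimethylcyclohex-1-en-1-yl trifluoromethanesulfonate
Product: 11 methyl (2E,6E)-9-[(4S)-4-acetoxy-2,6,6-trimethylcyclohex-1-en-1-yl]-3,7-dimethylnona-2,6-dienoate, via alkyl-9-BBN borane 10 (not isolated)
Conditions: 9-BBN, THF, 0 °C to rt; then 9, Pd(dppf)Cl2 (cat.), AsPh3, aq K3PO4, DMF, rt to 45 °C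
Reagents that add atoms: none
Why: 9-BBN should hydroborate only the terminal vinyl group (anti-Markovnikov) to the primary borane 10, and B-alkyl Suzuki–Miyaura coupling with the enol triflate then forms the C5–C6 sp2–sp3 bond with both alkene geometries retained.

Step 8
Reactants: 11 methyl (2E,6E)-9-[(4S)-4-acetoxy-2,6,6-trimethylcyclohex-1-en-1-yl]-3,7-dimethylnona-2,6-dienoate
Product: 14 methyl (2R,5R,9R,10R)-2-acetoxylabda-7,13E-dien-15-oate, via monocyclic C10 carbocation 12 (not isolated), via bicyclic C8 carbocation 13 (not isolated)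
Conditions: ClSO3H (excess), 2-nitropropane, −78 °C; then Et3N, aq NaHCO3
Reagents that add atoms: none
Why: Protonation of the tetrasubstituted C5=C10 ring alkene gives the tertiary C10 cation 12, C9 of the (E)-C8=C9 alkene adds to it to give the tertiary C8 cation 13, and loss of the axial H-7 leaves the C7=C8 double bond, the acid being regenerated. The closest known reaction is the superacid cation–olefin cyclization of monocyclic β-cyclogeranyl-type terpenoids to drimanes and labdanes, and ring B closes in the 6-endo-trig (Markovnikov) mode through a chair. C5 is controlled by the C2 acetoxy group: the ring should react from the half-chair that keeps this group equatorial, and the proton adds axially to C5 on the face anti to the pseudoaxial C4 methyl. C10 is controlled by C5, because C9 then bonds equatorially on the same face as the new H-5, which turns the C10 methyl axial (trans ring fusion, methyl trans to the C2 oxygen). C9 is controlled by the E geometry of C8=C9, which puts C11 equatorial and H-9 anti to the C10 methyl in the chair. The step must stop at the bicycle and place the alkene at C7=C8: the O-protonated C13=C14 enoate is not nucleophilic and the antiperiplanar axial H-7 is the one normally lost from such an 8-cation at −78 °C, while both ester groups are only O-protonated and return on quench.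

Step 9
Reactants: 14 methyl (2R,5R,9R,10R)-2-acetoxylabda-7,13E-dien-15-oate
Product: 15 methyl (2R,5R,9R,10R)-2-hydroxylabda-7,13E-dien-15-oate
Conditions: K2CO3, MeOH, rt
Reagents that add atoms: none
Why: Base-catalysed methanolysis (transesterification) should remove the unhindered equatorial acetate, while the conjugated methyl ester is only exchanged with itself.

Step 10
Reactants: 15 methyl (2R,5R,9R,10R)-2-hydroxylabda-7,13E-dien-15-oate
Product: 16 methyl (5R,9R,10R)-2-oxolabda-7,13E-dien-15-oate
Conditions: Dess–Martin periodinane, NaHCO3, CH2Cl2, rt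
Reagents that add atoms: none
Why: Dess–Martin oxidation gives the C2 ketone, which has no epimerisable stereocenter next to it because C1 and C3 are CH2 groups between quaternary carbons.

Step 11
Reactants: 16 methyl (5R,9R,10R)-2-oxolabda-7,13E-dien-15-oate
Product: 17 (2S,5R,9R,10R)-labda-7,13E-diene-2,15-diol
Conditions: DIBAL-H (excess), CH2Cl2, −78 to 0 °C; Rochelle salt work-up
Reagents that add atoms: none
Why: Hydride reduction turns the enoate into the allylic alcohol and should attack the C2 ketone from the equatorial side, because the axial path is blocked by the two syn-axial methyls on C4 and C10, so the new hydroxyl is axial and cis to the C10 methyl (substrate-controlled inversion of C2).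

Step 12
Reactants: 17 (2S,5R,9R,10R)-labda-7,13E-diene-2,15-diol
Product: 18 (2S,5R,9R,10R)-labda-7,13E-diene-2,15-diyl diacetate (target)
Conditions: Ac2O, pyridine, DMAP, CH2Cl2, rt to 40 °C
Reagents that add atoms: acetic anhydride, CC(=O)OC(C)=O
Why: DMAP-catalysed acetylation should esterify both the primary allylic hydroxyl and the hindered axial secondary hydroxyl to give the diacetate.

**Compound list**

1 | methyl (2E)-3,7-dimethylocta-2,6-dienoate (methyl geranate) | COC(=O)/C=C(\C)CCC=C(C)C | starting material
2 | methyl (2E,6E)-8-hydroxy-3,7-dimethylocta-2,6-dienoate | COC(=O)/C=C(\C)CC/C=C(\C)CO | intermediate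
3 | methyl (2E,6E)-3,7-dimethyl-8-oxoocta-2,6-dienoate | COC(=O)/C=C(\C)CC/C=C(\C)C=O | intermediate
4 | methyl (2E,6E)-3,7-dimethylnona-2,6,8-trienoate | COC(=O)/C=C(\C)CC/C=C(\C)C=C | intermediate
5 | ketoisophorone (2,6,6-trimethylcyclohex-2-ene-1,4-dione) | CC1=CC(=O)CC(C)(C)C1=O | starting material
6 | (R)-phorenol, (4R)-4-hydroxy-2,6,6-trimethylcyclohex-2-en-1-one | CC1=C[C@H](O)CC(C)(C)C1=O | intermediate
7 | (1R)-3,5,5-trimethyl-4-oxocyclohex-2-en-1-yl acetate | CC1=C[C@H](OC(C)=O)CC(C)(C)C1=O | intermediate
8 | lithium (4S)-4-acetoxy-2,6,6-trimethylcyclohex-1-en-1-olate | [Li+].[O-]C1=C(C)C[C@H](OC(C)=O)CC1(C)C | intermediate (not isolated)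
9 | (4S)-4-acetoxy-2,6,6-trimethylcyclohex-1-en-1-yl trifluoromethanesulfonate | O=S(=O)(OC1=C(C)C[C@H](OC(C)=O)CC1(C)C)C(F)(F)F | intermediate
10 | methyl (2E,6E)-9-(9-borabicyclo[3.3.1]nonan-9-yl)-3,7-dimethylnona-2,6-dienoate | COC(=O)/C=C(\C)CC/C=C(\C)CCB1C2CCCC1CCC2 | intermediate (not isolated)
11 | methyl (2E,6E)-9-[(4S)-4-acetoxy-2,6,6-trimethylcyclohex-1-en-1-yl]-3,7-dimethylnona-2,6-dienoate | COC(=O)/C=C(\C)CC/C=C(\C)CCC1=C(C)C[C@H](OC(C)=O)CC1(C)C | intermediate
12 | monocyclic C10 carbocation (H-5 in place, C2 acetoxy equatorial) | COC(=O)/C=C(\C)CC/C=C(\C)CC[C@H]1[C+](C)C[C@H](OC(C)=O)CC1(C)C | intermediate (not isolated)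
13 | bicyclic C8 carbocation (trans-fused) | COC(=O)/C=C(\C)CC[C@@H]1[C+](C)CC[C@@H]2C(C)(C)C[C@@H](OC(C)=O)C[C@@]12C | intermediate (not isolated)
14 | methyl (2R,5R,9R,10R)-2-acetoxylabda-7,13E-dien-15-oate (acetoxy equatorial, trans to the C10 methyl) | COC(=O)/C=C(\C)CC[C@@H]1C(C)=CC[C@@H]2C(C)(C)C[C@@H](OC(C)=O)C[C@@]12C | intermediate
15 | methyl (2R,5R,9R,10R)-2-hydroxylabda-7,13E-dien-15-oate | COC(=O)/C=C(\C)CC[C@@H]1C(C)=CC[C@@H]2C(C)(C)C[C@@H](O)C[C@@]12C | intermediate
16 | methyl (5R,9R,10R)-2-oxolabda-7,13E-dien-15-oate | COC(=O)/C=C(\C)CC[C@@H]1C(C)=CC[C@@H]2C(C)(C)CC(=O)C[C@@]12C | intermediate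
17 | (2S,5R,9R,10R)-labda-7,13E-diene-2,15-diol (2-hydroxyl axial, cis to the C10 methyl) | OC/C=C(\C)CC[C@@H]1C(C)=CC[C@@H]2C(C)(C)C[C@H](O)C[C@@]12C | intermediate
18 | (2S,5R,9R,10R)-labda-7,13E-diene-2,15-diyl diacetate | CC(=O)OC/C=C(\C)CC[C@@H]1C(C)=CC[C@@H]2C(C)(C)C[C@H](OC(C)=O)C[C@@]12C | target

**Totals and risks**

Total step count: 12. Longest linear sequence: 9 steps (steps 4–12 from ketoisophorone; the chain branch, steps 1–3 then 7–12, is equally long).

Steps most likely to fail:

Step 8. The facial control comes from a remote group and could run in the opposite sense if the C2 ester steers by bridging to the C10 cation (a 1,3-dioxan-2-ylium ion opened by C9 from the other face) instead of by its equatorial preference. The decalin would then form with the wrong absolute sense relative to C2; non-selective proton loss from the C8 cation (H-9 or H-17 instead of H-7) is a second weakness. The fallback changes the stereochemical plan and drops the inversion. It sets out from 5 and uses the mirror-image ring A. Transfer hydrogenation with the (S,S)-catalyst should give (S)-phorenol F1, and acetylation gives (1S)-3,5,5-trimethyl-4-oxocyclohex-2-en-1-yl acetate F2. Reductive triflation through lithium (4R)-4-acetoxy-2,6,6-trimethylcyclohex-1-en-1-olate F3 gives (4R)-4-acetoxy-2,6,6-trimethylcyclohex-1-en-1-yl trifluoromethanesulfonate F4. Coupling with borane 10 gives methyl (2E,6E)-9-[(4R)-4-acetoxy-2,6,6-trimethylcyclohex-1-en-1-yl]-3,7-dimethylnona-2,6-dienoate F5. The same acid closure, now running with the ester bridging C10, would give methyl (2S,5R,9R,10R)-2-acetoxylabda-7,13E-dien-15-oate F6, in which the acetate is already axial and cis to the C10 methyl. Reduction of both esters with DIBAL-H rejoins the route at 17.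

Step 7. Oxidative addition and transmetalation may be slow at the tetrasubstituted triflate flanked by the gem-dimethyl group, with competing triflate hydrolysis or β-hydride loss from the alkylpalladium. The fallback changes the nucleophile from boron to zinc. It sets out from borane 10, which is iodinated (I2, NaOMe, MeOH) to methyl (2E,6E)-9-iodo-3,7-dimethylnona-2,6-dienoate F7. Zinc insertion (Zn, LiCl, THF) gives methyl (2E,6E)-9-(iodozincio)-3,7-dimethylnona-2,6-dienoate F8. Negishi coupling of F8 with triflate 9 under a bulky Pd–NHC or Pd–P(t-Bu)3 catalyst returns to the route at 11.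

Step 6. Hydride may be delivered 1,2 instead of 1,4, or O-sulfonylation of the hindered enolate may be slow enough for acetyl transfer or cleavage to compete. The fallback separates the two events and replaces enolate trapping by electrophilic triflation. It sets out from 7, whose ring alkene is hydrogenated (H2, Rh/Al2O3, EtOAc) to (1S)-3,3,5-trimethyl-4-oxocyclohexyl acetate F9 (C5 epimers, both usable). This ketone can enolise only toward the methyl-bearing carbon, so Tf2O with 2,6-di-tert-butyl-4-methylpyridine in CH2Cl2 should give the same tetrasubstituted triflate, returning to the route at 9.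

Further compounds
F1 | step 8 | (S)-phorenol, (4S)-4-hydroxy-2,6,6-trimethylcyclohex-2-en-1-one | CC1=C[C@@H](O)CC(C)(C)C1=O
F2 | step 8 | (1S)-3,5,5-trimethyl-4-oxocyclohex-2-en-1-yl acetate | CC1=C[C@@H](OC(C)=O)CC(C)(C)C1=O
F3 | step 8 | lithium (4R)-4-acetoxy-2,6,6-trimethylcyclohex-1-en-1-olate | [Li+].[O-]C1=C(C)C[C@@H](OC(C)=O)CC1(C)C
F4 | step 8 | (4R)-4-acetoxy-2,6,6-trimethylcyclohex-1-en-1-yl trifluoromethanesulfonate | O=S(=O)(OC1=C(C)C[C@@H](OC(C)=O)CC1(C)C)C(F)(F)F
F5 | step 8 | methyl (2E,6E)-9-[(4R)-4-acetoxy-2,6,6-trimethylcyclohex-1-en-1-yl]-3,7-dimethylnona-2,6-dienoate | COC(=O)/C=C(\C)CC/C=C(\C)CCC1=C(C)C[C@@H](OC(C)=O)CC1(C)C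
F6 | step 8 | methyl (2S,5R,9R,10R)-2-acetoxylabda-7,13E-dien-15-oate | COC(=O)/C=C(\C)CC[C@@H]1C(C)=CC[C@@H]2C(C)(C)C[C@H](OC(C)=O)C[C@@]12C
F7 | step 7 | methyl (2E,6E)-9-iodo-3,7-dimethylnona-2,6-dienoate | COC(=O)/C=C(\C)CC/C=C(\C)CCI
F8 | step 7 | methyl (2E,6E)-9-(iodozincio)-3,7-dimethylnona-2,6-dienoate | COC(=O)/C=C(\C)CC/C=C(\C)CC[Zn]I
F9 | step 6 | (1S)-3,3,5-trimethyl-4-oxocyclohexyl acetate (C5 epimer mixture) | CC1C[C@H](OC(C)=O)CC(C)(C)C1=O
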